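**Plan**

1. Numbering (target and all ring intermediates): O1, C2 (C–Me, cyclohexyl), C3 (CHOH), C4 (CH2), C5 (CHBr), C6 (CMe2); cyclohexane C1′, C3′ (Cl), C4′ (Br, Me).
2. Retrosynthesis: the C5–Br, C4′–Br and O1–C6 bonds are undone together (oxane ⇒ 5-(2-benzyloxypropan-2-yl)oxolane with O1 on C5; bromochloride ⇒ chlorohydrin ⇒ cyclohexene). The oxolane is then cut at O1–C2 and C4–C5 into a tertiary allylsilane (C2–C3=C4) and an α-alkoxy aldehyde (C5=O1, C6).
3. Forward: the cyclohexene comes from (4R)-limonene oxide; the oxolane is closed by a [3+2] annulation; the oxane arises last by ring enlargement of the oxolane, in the operation that also installs the tertiary bromide.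
4. Enabling feature: C2 is fully substituted and carries silicon next to the C3=C4 bond, so C4 is nucleophilic and, after a 1,2-silyl shift to C3, C2 becomes the cationic end 1,3 to it. A C5=O1 carbonyl can therefore bridge C4 and C2, and silicon is left on C3, where the hydroxyl is needed.
5. Second feature: in the oxolane, O1 is 1,2 to the tertiary exocyclic C6, so ionisation at C6 gives a bicyclic epoxonium ion that bromide opens at C5 with inversion (oxolane → 5-bromo-6,6-dimethyloxane).
6. Stereochemistry: C1′ from limonene; C2 from catalyst-controlled allylic silylation, transferred with inversion; C5 from the chelate-controlled annulation, then inverted by bromide; C3 from hydride attack anti to cyclohexenyl; C3′/C4′ from trans-diaxial chlorohydroxylation and bromide substitution with retention via the chloronium ion.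

Key step: step 9

**Route**

Step 1
Reactants: 1 (4R)-limonene 1,2-oxide [(4R)-1-methyl-4-(prop-1-en-2-yl)-7-oxabicyclo[4.1.0]heptane, commercial cis/trans epoxide mixture]
Product: 3 1-[(3R)-6-methyl-7-oxabicyclo[4.1.0]heptan-3-yl]ethan-1-one (both epoxide epimers), via ozonide 2 (not isolated)
Conditions: O3, CH2Cl2, −78 °C; then Me2S, −78 → 23 °C
Reagents that add atoms: ozone ([O-][O+]=O)
Why: Ozonolysis with reductive work-up cleaves the only C=C bond (the isopropenyl group) to the methyl ketone, while the epoxide that masks the ring alkene is inert and the C1′ centre is untouched.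

Step 2
Reactants: 3 1-[(3R)-6-methyl-7-oxabicyclo[4.1.0]heptan-3-yl]ethan-1-one
Product: 5 1-[(1R)-4-methylcyclohex-3-en-1-yl]ethan-1-one, via iodohydrin 4 (not isolated)
Conditions: Zn, NaI, NaOAc, AcOH, 23 °C
Reagents that add atoms: none
Why: Reductive deoxygenation of the epoxide (iodide opens it, zinc eliminates the β-iodo alcohol) should return the trisubstituted ring alkene from both epoxide epimers without touching the ketone.

Step 3
Reactants: 5 1-[(1R)-4-methylcyclohex-3-en-1-yl]ethan-1-one; 6 triethyl phosphonoacetate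
Product: 7 ethyl (2E)-3-[(1R)-4-methylcyclohex-3-en-1-yl]but-2-enoate
Conditions: NaH, THF, 0 → 50 °C (anion of 6 preformed); minor (Z)-isomer removed by chromatography
Reagents that add atoms: none
Why: Horner–Wadsworth–Emmons olefination of the methyl ketone should give mainly the (E)-enoate (ester trans to the larger cyclohexenyl group), and the weakly basic phosphonate anion should not enolise the ketone toward C1′.

Step 4
Reactants: 7 ethyl (2E)-3-[(1R)-4-methylcyclohex-3-en-1-yl]but-2-enoate
Product: 8 (2E)-3-[(1R)-4-methylcyclohex-3-en-1-yl]but-2-en-1-ol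
Conditions: i-Bu2AlH (2.2 equiv), CH2Cl2, −78 → 0 °C; KNaC4H4O6 (aq.)
Reagents that add atoms: none
Why: 1,2-Reduction of the conjugated ester by the aluminium hydride gives the allylic alcohol with the alkene geometry retained.

Step 5
Reactants: 8 (2E)-3-[(1R)-4-methylcyclohex-3-en-1-yl]but-2-en-1-ol
Product: 9 diethyl (2E)-3-[(1R)-4-methylcyclohex-3-en-1-yl]but-2-en-1-yl phosphate
Conditions: ClP(O)(OEt)2, pyridine, DMAP (cat.), CH2Cl2, 0 °C
Reagents that add atoms: diethyl chlorophosphate (CCOP(=O)(Cl)OCC)
Why: O-Phosphorylation of the primary allylic alcohol installs the leaving group used in copper-catalysed allylic substitution.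

Step 6
Reactants: 9 diethyl (2E)-3-[(1R)-4-methylcyclohex-3-en-1-yl]but-2-en-1-yl phosphate
Product: 10 dimethyl{(2S)-2-[(1R)-4-methylcyclohex-3-en-1-yl]but-3-en-2-yl}phenylsilane
Conditions: PhMe2Si–Bpin, CuCl (5 mol %), chiral imidazolinium chloride (carbene precursor, 6 mol %), NaOMe, THF, 0 °C
Reagents that add atoms: (dimethylphenylsilyl)boronic acid pinacol ester (C[Si](C)(c1ccccc1)B1OC(C)(C)C(C)(C)O1)
Why: Copper-catalysed γ-selective (SN2′) allylic silylation, precedented for γ,γ-disubstituted (E)-allylic phosphates, should form the silicon-bearing quaternary centre C2 under catalyst control (the ring centre is too remote to interfere), the ligand antipode being chosen for the (2S)-silane.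

Step 7
Reactants: 11 2-methylbut-3-en-2-ol
Product: 12 {[(2-methylbut-3-en-2-yl)oxy]methyl}benzene
Conditions: NaH, BnBr, Bu4NI (cat.), THF/DMF, 0 → 23 °C
Reagents that add atoms: benzyl bromide (BrCc1ccccc1)
Why: Williamson etherification of the tertiary alkoxide with the reactive benzylic halide gives the benzyl ether that later serves as chelating group and as leaving group.

Step 8
Reactants: 12 {[(2-methylbut-3-en-2-yl)oxy]methyl}benzene
Product: 14 2-(benzyloxy)-2-methylpropanal, via ozonide 13 (not isolated)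
Conditions: O3, CH2Cl2, −78 °C; then Me2S, −78 → 23 °C
Reagents that add atoms: ozone ([O-][O+]=O)
Why: Ozonolysis of the vinyl group with reductive work-up gives the non-enolisable α-alkoxy aldehyde.

Step 9
Reactants: 10 dimethyl{(2S)-2-[(1R)-4-methylcyclohex-3-en-1-yl]but-3-en-2-yl}phenylsilane; 14 2-(benzyloxy)-2-methylpropanal
Product: 15 {(2S,3R,5R)-5-[2-(benzyloxy)propan-2-yl]-2-methyl-2-[(1R)-4-methylcyclohex-3-en-1-yl]oxolan-3-yl}dimethyl(phenyl)silane (methyl, silyl and the C5 arm all cis; cyclohexenyl trans)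
Conditions: SnCl4 (1.05 equiv, promoter), CH2Cl2, −78 °C (14 pre-complexed, then 10); NaHCO3 (aq.) quench at −78 °C
Reagents that add atoms: none
Why: Proposed new method: the SnCl4 chelate of 14 (carbonyl O and benzyloxy O) is attacked at its carbonyl carbon C5 by the terminal alkene carbon C4 of 10 on the face anti to silicon (anti-SE2′), the β-silyl cation at C3 is bridged by silicon, a suprafacial 1,2-silyl shift moves the charge to the tertiary C2, and the tin-bound oxygen O1 closes on C2 anti to silicon. The closest known reaction is the Lewis-acid [3+2] annulation of α-monosubstituted allylsilanes with aldehydes to 3-silyloxolanes; the extension is to an α,α-disubstituted allylsilane, so that the new C–O bond is made at a fully substituted carbon. The oxolane closes in a 5-endo fashion with respect to the silicon-bridged C2–C3 unit (capture of a tertiary cation by an alkoxide four atoms away), which is the closure mode of all such annulations. C2 is set by the configuration of 10 (silicon is replaced by O1 with inversion, methyl taking the less crowded inside position of the allyl unit), C3 by the shift itself (silicon ends trans to O1 and cis to the C2 methyl group), and C5 by the chelated open transition state, in which the bulky SnCl4-bound carbonyl oxygen lies anti to the C3=C4 bond and the CMe2OBn arm sits on the side of the vinylic hydrogen, the arrangement known to give the 2,5-trans series (arm trans to cyclohexenyl). The step needs ring closure to outrun loss of silicon (plain allyl transfer); the poorly ionising phenyldimethylsilyl group, the low temperature and the tertiary, well-stabilised cation at C2 next to a nearby tin alkoxide should secure this.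

Step 10
Reactants: 15 {(2S,3R,5R)-5-[2-(benzyloxy)propan-2-yl]-2-methyl-2-[(1R)-4-methylcyclohex-3-en-1-yl]oxolan-3-yl}dimethyl(phenyl)silane
Product: 16 (2S,3R,5R)-5-[2-(benzyloxy)propan-2-yl]-2-methyl-2-[(1R)-4-methylcyclohex-3-en-1-yl]oxolan-3-ol
Conditions: t-BuOOH, KH, Bu4NF (promoter), N-methylpyrrolidone, 23 → 70 °C
Reagents that add atoms: tert-butyl hydroperoxide (CC(C)(C)OO)
Why: Tamao–Fleming oxidation under basic conditions (phenyl cleavage at silicon, then migration of C3 from silicon to peroxide oxygen) replaces C–Si by C–OH with retention and tolerates the ring alkene and the benzyl ether.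

Step 11
Reactants: 16 (2S,3R,5R)-5-[2-(benzyloxy)propan-2-yl]-2-methyl-2-[(1R)-4-methylcyclohex-3-en-1-yl]oxolan-3-ol
Product: 17 (2S,5R)-5-[2-(benzyloxy)propan-2-yl]-2-methyl-2-[(1R)-4-methylcyclohex-3-en-1-yl]oxolan-3-one
Conditions: Dess–Martin periodinane, NaHCO3, CH2Cl2, 23 °C
Reagents that add atoms: none
Why: Dess–Martin oxidation of the secondary alcohol clears the C3 centre (the silyl shift places oxygen cis to methyl, the target needs it cis to cyclohexyl) without risk to the quaternary C2 or to C5.

Step 12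
Reactants: 17 (2S,5R)-5-[2-(benzyloxy)propan-2-yl]-2-methyl-2-[(1R)-4-methylcyclohex-3-en-1-yl]oxolan-3-one
Product: 18 (2S,3S,5R)-5-[2-(benzyloxy)propan-2-yl]-2-methyl-2-[(1R)-4-methylcyclohex-3-en-1-yl]oxolan-3-ol
Conditions: LiBH(s-Bu)3, THF, −78 °C; then H2O
Reagents that add atoms: none
Why: The bulky hydride should add to the carbonyl face that carries the C2 methyl group, anti to the larger cyclohexenyl substituent, placing the hydroxyl cis to cyclohexenyl, (3S).

Step 13
Reactants: 18 (2S,3S,5R)-5-[2-(benzyloxy)propan-2-yl]-2-methyl-2-[(1R)-4-methylcyclohex-3-en-1-yl]oxolan-3-ol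
Product: 19 (1S,2S,4R)-4-{(2S,3S,5R)-5-[2-(benzyloxy)propan-2-yl]-3-hydroxy-2-methyloxolan-2-yl}-2-chloro-1-methylcyclohexan-1-ol
Conditions: N-chlorosuccinimide, acetone/H2O (4:1), 0 °C
Reagents that add atoms: N-chlorosuccinimide (O=C1CCC(=O)N1Cl); water (O)
Why: Chlorohydroxylation of the trisubstituted ring alkene: chlorine should add to the face anti to the equatorial C1′ substituent and water open the chloronium ion at the tertiary C4′ in the trans-diaxial sense (Markovnikov and Fürst–Plattner rules agree), the facial course known for bromohydrin formation from limonene-type alkenes, setting (3′S)-Cl and (4′S)-OH.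

Step 14
Reactants: 19 (1S,2S,4R)-4-{(2S,3S,5R)-5-[2-(benzyloxy)propan-2-yl]-3-hydroxy-2-methyloxolan-2-yl}-2-chloro-1-methylcyclohexan-1-ol
Product: 21 (2S,3S,5S)-5-bromo-2-[(1R,3S,4S)-4-bromo-3-chloro-4-methylcyclohexyl]-2,6,6-trimethyloxan-3-ol (CID46881070), via trimethylsilyl ether 20 (not isolated)
Conditions: Me3SiBr (6 equiv), ZnBr2 (cat.), CH2Cl2, −40 → 0 °C; then MeOH, 0 °C
Reagents that add atoms: bromotrimethylsilane (C[Si](C)(C)Br)
Why: Proposed new method: Me3SiBr/ZnBr2 should ionise both tertiary C–O bonds with neighbouring-group help, (a) at C4′ the trans-diaxial chlorine bridges as a chloronium ion that bromide opens at the tertiary carbon, giving the tertiary bromide with retention, and (b) at C6 the ring oxygen O1 bridges C6 and C5 as a bicyclic epoxonium ion that bromide opens either at C6 (a tertiary bromide that re-ionises) or, irreversibly under these conditions, at C5 with inversion, so that the oxolane O1–C5 bond is traded for the oxane O1–C6 bond and the equatorial (5S) bromide is set, while the C3 hydroxyl is masked in the flask as its silyl ether and freed by methanol; the closest known reactions are the ring enlargement of 2-(1-sulfonyloxyalkyl)oxolanes to 3-acyloxyoxanes through the same kind of oxonium ion and the thermodynamic isomerisation of 2-(halomethyl)pyrrolidines to 3-halopiperidines, and the oxonium ion is the one that links the 5-exo and 6-endo products of bromoetherification.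

**Compound list**

1 | (4R)-limonene 1,2-oxide, cis/trans mixture | CC(=C)[C@@H]1CCC2(C)OC2C1 | starting material
2 | 3-methyl-3-[(3R)-6-methyl-7-oxabicyclo[4.1.0]heptan-3-yl]-1,2,4-trioxolane (ozonide) | CC1(OCOO1)[C@@H]2CCC3(C)OC3C2 | intermediate
3 | 1-[(3R)-6-methyl-7-oxabicyclo[4.1.0]heptan-3-yl]ethan-1-one (epoxide epimers) | CC(=O)[C@@H]1CCC2(C)OC2C1 | intermediate
4 | 1-[(1R)-3-hydroxy-4-iodo-4-methylcyclohexyl]ethan-1-one (iodohydrin, isomer mixture) | CC(=O)[C@@H]1CCC(C)(I)C(O)C1 | intermediate
5 | 1-[(1R)-4-methylcyclohex-3-en-1-yl]ethan-1-one | CC(=O)[C@@H]1CCC(C)=CC1 | intermediate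
6 | triethyl phosphonoacetate | CCOC(=O)CP(=O)(OCC)OCC | starting material
7 | ethyl (2E)-3-[(1R)-4-methylcyclohex-3-en-1-yl]but-2-enoate | C/C(=C\C(=O)OCC)[C@@H]1CCC(C)=CC1 | intermediate
8 | (2E)-3-[(1R)-4-methylcyclohex-3-en-1-yl]but-2-en-1-ol | C/C(=C\CO)[C@@H]1CCC(C)=CC1 | intermediate
9 | diethyl (2E)-3-[(1R)-4-methylcyclohex-3-en-1-yl]but-2-en-1-yl phosphate | C/C(=C\COP(=O)(OCC)OCC)[C@@H]1CCC(C)=CC1 | intermediate
10 | dimethyl{(2S)-2-[(1R)-4-methylcyclohex-3-en-1-yl]but-3-en-2-yl}phenylsilane | C=C[C@](C)([Si](C)(C)c1ccccc1)[C@@H]1CCC(C)=CC1 | intermediate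
11 | 2-methylbut-3-en-2-ol | CC(C)(O)C=C | starting material
12 | {[(2-methylbut-3-en-2-yl)oxy]methyl}benzene | CC(C)(OCc1ccccc1)C=C | intermediate
13 | 3-[2-(benzyloxy)propan-2-yl]-1,2,4-trioxolane (ozonide) | CC(C)(OCc1ccccc1)C1OCOO1 | intermediate
14 | 2-(benzyloxy)-2-methylpropanal | CC(C)(OCc1ccccc1)C=O | intermediate
15 | {(2S,3R,5R)-5-[2-(benzyloxy)propan-2-yl]-2-methyl-2-[(1R)-4-methylcyclohex-3-en-1-yl]oxolan-3-yl}dimethyl(phenyl)silane | C[C@@]1([C@@H]2CCC(C)=CC2)O[C@@H](C(C)(C)OCc2ccccc2)C[C@H]1[Si](C)(C)c1ccccc1 | intermediate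
16 | (2S,3R,5R)-5-[2-(benzyloxy)propan-2-yl]-2-methyl-2-[(1R)-4-methylcyclohex-3-en-1-yl]oxolan-3-ol | C[C@@]1([C@@H]2CCC(C)=CC2)O[C@@H](C(C)(C)OCc2ccccc2)C[C@H]1O | intermediate
17 | (2S,5R)-5-[2-(benzyloxy)propan-2-yl]-2-methyl-2-[(1R)-4-methylcyclohex-3-en-1-yl]oxolan-3-one | C[C@@]1([C@@H]2CCC(C)=CC2)O[C@@H](C(C)(C)OCc2ccccc2)CC1=O | intermediate
18 | (2S,3S,5R)-5-[2-(benzyloxy)propan-2-yl]-2-methyl-2-[(1R)-4-methylcyclohex-3-en-1-yl]oxolan-3-ol | C[C@@]1([C@@H]2CCC(C)=CC2)O[C@@H](C(C)(C)OCc2ccccc2)C[C@@H]1O | intermediate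
19 | (1S,2S,4R)-4-{(2S,3S,5R)-5-[2-(benzyloxy)propan-2-yl]-3-hydroxy-2-methyloxolan-2-yl}-2-chloro-1-methylcyclohexan-1-ol | C[C@@]1([C@@H]2CC[C@](C)(O)[C@@H](Cl)C2)O[C@@H](C(C)(C)OCc2ccccc2)C[C@@H]1O | intermediate
20 | {[(2S,3S,5S)-5-bromo-2-[(1R,3S,4S)-4-bromo-3-chloro-4-methylcyclohexyl]-2,6,6-trimethyloxan-3-yl]oxy}trimethylsilane | CC1(C)O[C@@](C)([C@@H]2CC[C@](C)(Br)[C@@H](Cl)C2)[C@@H](O[Si](C)(C)C)C[C@@H]1Br | intermediate
21 | (2S,3S,5S)-5-bromo-2-[(1R,3S,4S)-4-bromo-3-chloro-4-methylcyclohexyl]-2,6,6-trimethyloxan-3-ol | CC1(C)O[C@@](C)([C@@H]2CC[C@](C)(Br)[C@@H](Cl)C2)[C@@H](O)C[C@@H]1Br | target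

**Count and risks**

Total steps: 14. Longest linear sequence: 12 steps (steps 1–6 and 9–14, from 1); steps 7–8 make the aldehyde branch.

Steps most likely to fail:

1. Step 9 (Proposed new method). The silyl group may be lost from the β-silyl cation before the shift and ring closure (plain allyl transfer), or a non-chelated transition state may operate and give the 2,5-cis series. The fallback uses known chemistry, sets out from 10 (with 14) and comes back at 16, so that steps 9 and 10 are bypassed. With TiCl4 in CH2Cl2 at −78 °C the same pair is steered deliberately into the Hosomi–Sakurai allylation (anti-SE2′, chelate control, chirality transfer from the C–Si centre to the carbinol centre), which should give (3R,5E)-2-(benzyloxy)-2-methyl-6-[(1R)-4-methylcyclohex-3-en-1-yl]hept-5-en-3-ol F1. Hydroxyl-directed, catalyst-controlled epoxidation of the homoallylic alkene (VO(Oi-Pr)3, chiral bis-hydroxamic acid ligand, cumene hydroperoxide, toluene) should leave the ring alkene alone and give the 1,3-anti epoxy alcohol (2R)-3-(benzyloxy)-3-methyl-1-{(2R,3R)-3-methyl-3-[(1R)-4-methylcyclohex-3-en-1-yl]oxiran-2-yl}butan-2-ol F2. Camphorsulfonic acid in CH2Cl2 at 0 °C should then close the oxolane by attack of the hydroxyl on the tertiary oxirane carbon with inversion, which gives 16.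

2. Step 14 (Proposed new method). Bromide may return to the tertiary C6 faster than it opens the oxonium ion at C5, so that the material stays at the oxolane stage, or acid may ionise the C2–O1 bond. The fallback uses known chemistry, sets out from 19 and comes back at 21. Me3SiBr at −78 °C without ZnBr2 (tertiary ether and alcohol to tertiary bromides, no equilibration) should give (2S,3S,5R)-2-[(1R,3S,4S)-4-bromo-3-chloro-4-methylcyclohexyl]-5-(2-bromopropan-2-yl)-2-methyloxolan-3-ol F3. Zinc in EtOH/AcOH opens the β-bromo ether (Boord elimination) and at the same time returns the ring alkene from the vicinal bromochloride, giving (2S,3S)-6-methyl-2-[(1R)-4-methylcyclohex-3-en-1-yl]hept-5-ene-2,3-diol F4. Bromoetherification (2,4,4,6-tetrabromocyclohexa-2,5-dien-1-one, MeNO2, 0 °C; 6-endo attack of the tertiary hydroxyl on the bromonium ion of the prenyl alkene, bromine equatorial in the chair) should give (2S,3S,5S)-5-bromo-2,6,6-trimethyl-2-[(1R)-4-methylcyclohex-3-en-1-yl]oxan-3-ol F5. Chlorohydroxylation as in step 13 then gives (1S,2S,4R)-4-[(2S,3S,5S)-5-bromo-3-hydroxy-2,6,6-trimethyloxan-2-yl]-2-chloro-1-methylcyclohexan-1-ol F6, and Me3SiBr replaces only the tertiary cyclohexyl hydroxyl (retention through the chloronium ion) to give 21.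

3. Step 13. Chloronium formation may show poor facial selectivity (it is less reversible than bromonium formation), and the C3 hydroxyl may take part. The fallback sets out from 18 and comes back at 19. N-Bromosuccinimide in acetone/H2O should give, with the high facial selectivity known for limonene-type alkenes, the bromohydrin (1S,2S,4R)-4-{(2S,3S,5R)-5-[2-(benzyloxy)propan-2-yl]-3-hydroxy-2-methyloxolan-2-yl}-2-bromo-1-methylcyclohexan-1-ol F7. K2CO3 in MeOH closes it to the epoxide with oxygen cis to the side chain, (2S,3S,5R)-5-[2-(benzyloxy)propan-2-yl]-2-methyl-2-[(1R,3R,6S)-6-methyl-7-oxabicyclo[4.1.0]heptan-3-yl]oxolan-3-ol F8. Li2CuCl4 in THF opens this epoxide at the secondary carbon in the trans-diaxial sense to give 19.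

Further compounds
F1 | step 9 | (3R,5E)-2-(benzyloxy)-2-methyl-6-[(1R)-4-methylcyclohex-3-en-1-yl]hept-5-en-3-ol | C/C(=C\C[C@@H](O)C(C)(C)OCc1ccccc1)[C@@H]1CCC(C)=CC1
F2 | step 9 | (2R)-3-(benzyloxy)-3-methyl-1-{(2R,3R)-3-methyl-3-[(1R)-4-methylcyclohex-3-en-1-yl]oxiran-2-yl}butan-2-ol | C[C@]1([C@@H]2CCC(C)=CC2)O[C@@H]1C[C@@H](O)C(C)(C)OCc1ccccc1
F3 | step 14 | (2S,3S,5R)-2-[(1R,3S,4S)-4-bromo-3-chloro-4-methylcyclohexyl]-5-(2-bromopropan-2-yl)-2-methyloxolan-3-ol | C[C@@]1([C@@H]2CC[C@](C)(Br)[C@@H](Cl)C2)O[C@@H](C(C)(C)Br)C[C@@H]1O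
F4 | step 14 | (2S,3S)-6-methyl-2-[(1R)-4-methylcyclohex-3-en-1-yl]hept-5-ene-2,3-diol | CC(C)=CC[C@H](O)[C@@](C)(O)[C@@H]1CCC(C)=CC1
F5 | step 14 | (2S,3S,5S)-5-bromo-2,6,6-trimethyl-2-[(1R)-4-methylcyclohex-3-en-1-yl]oxan-3-ol | CC1(C)O[C@@](C)([C@@H]2CCC(C)=CC2)[C@@H](O)C[C@@H]1Br
F6 | step 14 | (1S,2S,4R)-4-[(2S,3S,5S)-5-bromo-3-hydroxy-2,6,6-trimethyloxan-2-yl]-2-chloro-1-methylcyclohexan-1-ol | CC1(C)O[C@@](C)([C@@H]2CC[C@](C)(O)[C@@H](Cl)C2)[C@@H](O)C[C@@H]1Br
F7 | step 13 | (1S,2S,4R)-4-{(2S,3S,5R)-5-[2-(benzyloxy)propan-2-yl]-3-hydroxy-2-methyloxolan-2-yl}-2-bromo-1-methylcyclohexan-1-ol | C[C@@]1([C@@H]2CC[C@](C)(O)[C@@H](Br)C2)O[C@@H](C(C)(C)OCc2ccccc2)C[C@@H]1O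
F8 | step 13 | (2S,3S,5R)-5-[2-(benzyloxy)propan-2-yl]-2-methyl-2-[(1R,3R,6S)-6-methyl-7-oxabicyclo[4.1.0]heptan-3-yl]oxolan-3-ol | C[C@@]1([C@@H]2CC[C@]3(C)O[C@@H]3C2)O[C@@H](C(C)(C)OCc2ccccc2)C[C@@H]1O
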